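**Plan**

- Cuts, in retrosynthetic order: the C1/C10 epoxide back to the E alkene, the C8–O acyl bond (epoxy acid 33), C11=C13 back to the lactone CH2, then C9–C10 of the ten-membered ring, then C6–C7 together with the lactone C–O (aldol–lactonisation), then C3–C4 (alkenyl addition).
- Enabling feature: in ring A (C1–C10) the E alkene C1=C10 carries its methyl on C10, C10 is bonded to the methylene C9, and the neighbouring C8 bears oxygen. An E alkenyl iodide at C10 and a C9 alkylborane obtained from a C8 enol ether therefore meet exactly at C9–C10.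
- Forward: fragments 4 and 8 are joined at C3–C4; the chain is extended at C6–C7 while the γ-lactone (ring B) closes; ring A closes by hydroboration and B-alkyl Suzuki–Miyaura coupling; methylenation, acylation and epoxidation finish the synthesis.
- Stereochemistry: C3 from a ligand-controlled alkenylzinc addition; C6 and C7 from an Evans syn aldol; C8 from hydroboration steered by C7; the side-chain epoxide from a Sharpless epoxidation; C1/C10 from peracid attack on the outer face of the macrocycle. Both alkene geometries are stored in iodides 3 and 7.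

Key step: step 14

Remark: atoms are numbered as in germacranolides (ring C1–C10, lactone O–C6 and C7–C11–C12, C13 exocyclic, C14 on C10, C15 on C4). Compounds 1, 5, 15, 16, 31 and both enantiomers of 3-exo-morpholinoisoborneol (MIB) are taken as purchasable.

Step 1
Reactants: 1 but-2-yn-1-ol
Product: 3 (2Z)-3-iodobut-2-en-1-ol, via alkenylalanate 2 (not isolated)
Conditions: NaAlH2(OCH2CH2OMe)2, THF, 0 °C → rt; then I2, −78 °C → rt
Reagents that add atoms: iodine, II
Why: Alkoxide-directed trans-hydroalumination places aluminium on C3 inside a five-membered alanate and iodinolysis with retention gives the Z iodide (hydroalumination–iodination of a propargylic alcohol).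

Step 2
Reactants: 3 (2Z)-3-iodobut-2-en-1-ol
Product: 4 tert-butyl{[(2Z)-3-iodobut-2-en-1-yl]oxy}dimethylsilane
Conditions: TBSCl, imidazole, CH2Cl2, 0 °C → rt
Reagents that add atoms: tert-butyldimethylsilyl chloride, CC(C)(C)[Si](C)(C)Cl
Why: Routine silylation of a primary alcohol, needed so that the later iodine–lithium exchange is not quenched.

Step 3
Reactants: 5 pent-3-yn-1-ol
Product: 7 (3E)-4-iodopent-3-en-1-ol, via alkenylzirconocene 6 (not isolated)
Conditions: Cp2Zr(H)Cl (2.5 equiv), THF, rt; then I2, 0 °C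
Reagents that add atoms: iodine, II
Why: Syn hydrozirconation of the 2-alkyne, equilibrated by excess hydride so that zirconium sits on the methyl-bearing carbon, followed by iodinolysis with retention, gives the E 2-iodo-2-alkene (hydrozirconation–iodination).

Step 4
Reactants: 7 (3E)-4-iodopent-3-en-1-ol
Product: 8 (3E)-4-iodopent-3-enal
Conditions: Dess–Martin periodinane, NaHCO3, CH2Cl2, 0 °C; used crude at once
Reagents that add atoms: none
Why: Buffered Dess–Martin oxidation gives the β,γ-unsaturated aldehyde under neutral conditions that should not move the alkene into conjugation.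

Step 5
Reactants: 4 tert-butyl{[(2Z)-3-iodobut-2-en-1-yl]oxy}dimethylsilane (2.2 equiv); 8 (3E)-4-iodopent-3-enal
Product: 11 (2Z,4S,6E)-1-[(tert-butyldimethylsilyl)oxy]-7-iodo-3-methylocta-2,6-dien-4-ol, via alkenyllithium 9 (not isolated), via dialkenylzinc 10 (not isolated)
Conditions: t-BuLi (4.4 equiv), Et2O, −78 °C; ZnBr2 (1.1 equiv), −78 → 0 °C; TEEDA, (2R)-(+)-3-exo-morpholinoisoborneol (10 mol%), toluene; then 8, −20 → 0 °C
Reagents that add atoms: none
Why: Iodine–lithium exchange and transmetalation to zinc keep the Z geometry, and the amino-alcohol-catalysed alkenylzinc addition with the (2R) ligand (its (2S) antipode is Si-selective) should deliver the alkenyl group to the Re face of the aldehyde, which corresponds to 4S (C3 of the target); the zinc reagent leaves the second alkenyl iodide untouched.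

Step 6
Reactants: 11 (2Z,4S,6E)-1-[(tert-butyldimethylsilyl)oxy]-7-iodo-3-methylocta-2,6-dien-4-ol
Product: 12 (2Z,4S,6E)-1-[(tert-butyldimethylsilyl)oxy]-7-iodo-3-methylocta-2,6-dien-4-yl benzoate
Conditions: BzCl, pyridine, DMAP (cat.), CH2Cl2, 0 °C → rt
Reagents that add atoms: benzoyl chloride, O=C(Cl)c1ccccc1
Why: DMAP-catalysed acylation of the secondary allylic alcohol installs the C3 benzoate of the target with retention.

Step 7
Reactants: 12 (2Z,4S,6E)-1-[(tert-butyldimethylsilyl)oxy]-7-iodo-3-methylocta-2,6-dien-4-yl benzoate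
Product: 13 (2Z,4S,6E)-1-hydroxy-7-iodo-3-methylocta-2,6-dien-4-yl benzoate
Conditions: HF·pyridine, pyridine, THF, 0 °C
Reagents that add atoms: none
Why: Buffered acidic fluoride removes the primary allylic silyl ether without the 1,4-benzoyl shift that a basic fluoride source could trigger across the Z alkene.

Step 8
Reactants: 13 (2Z,4S,6E)-1-hydroxy-7-iodo-3-methylocta-2,6-dien-4-yl benzoate
Product: 14 (2Z,4S,6E)-7-iodo-3-methyl-1-oxoocta-2,6-dien-4-yl benzoate
Conditions: Dess–Martin periodinane, NaHCO3, CH2Cl2, 0 °C; used without chromatography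
Reagents that add atoms: none
Why: Neutral Dess–Martin oxidation of the allylic alcohol should keep the Z enal from isomerising, as in nerol-to-neral oxidations.

Step 9
Reactants: 15 (4S)-4-benzyl-1,3-oxazolidin-2-one; 16 methyl 4-chloro-4-oxobutanoate
Product: 17 methyl 4-[(4S)-4-benzyl-2-oxo-1,3-oxazolidin-3-yl]-4-oxobutanoate
Conditions: Et3N, DMAP (cat.), CH2Cl2, 0 °C → rt
Reagents that add atoms: none
Why: DMAP-catalysed N-acylation of the oxazolidinone by the acid chloride gives the succinate imide.

Step 10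
Reactants: 17 methyl 4-[(4S)-4-benzyl-2-oxo-1,3-oxazolidin-3-yl]-4-oxobutanoate; 14 (2Z,4S,6E)-7-iodo-3-methyl-1-oxoocta-2,6-dien-4-yl benzoate
Product: 20 (4S)-4-benzyl-3-({(2R,3S)-2-[(1Z,3S,5E)-3-(benzoyloxy)-6-iodo-2-methylhepta-1,5-dien-1-yl]-5-oxooxolan-3-yl}carbonyl)-1,3-oxazolidin-2-one, via boron enolate 18 (not isolated), via aldol adduct 19 (not isolated)
Conditions: Bu2BOTf, iPr2NEt, CH2Cl2, 0 °C; 14, −78 → 0 °C; pH 7 buffer, MeOH, H2O2, 0 °C; then PPTS (cat.), CH2Cl2, rt
Reagents that add atoms: none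
Why: Evans syn aldol: the Z boron enolate reacts through a chair transition state on the face away from the benzyl group, setting C7 and C6, and the C6 hydroxyl then closes onto the methyl ester to give the trans-disubstituted γ-lactone (ring B).

Step 11
Reactants: 20 trans-lactone imide
Product: 21 S-ethyl (2R,3S)-2-[(1Z,3S,5E)-3-(benzoyloxy)-6-iodo-2-methylhepta-1,5-dien-1-yl]-5-oxooxolane-3-carbothioate
Conditions: EtSH, n-BuLi, THF, 0 °C
Reagents that add atoms: ethanethiol, CCS
Why: Lithium ethanethiolate attacks the exocyclic imide carbonyl and expels the oxazolidinone (thiolate transacylation of an N-acyloxazolidinone), a soft nucleophile that should spare the lactone and the benzoate.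

Step 12
Reactants: 21 S-ethyl thioester
Product: 22 (1Z,3S,5E)-1-[(2R,3S)-3-acetyl-5-oxooxolan-2-yl]-6-iodo-2-methylhepta-1,5-dien-3-yl benzoate
Conditions: Me2CuLi (from MeLi and CuI), Et2O, −78 °C
Reagents that add atoms: lithium dimethylcuprate, [Li+].C[Cu-]C
Why: Thioesters are converted into ketones by lithium dialkylcuprates at low temperature (cuprate ketone synthesis), where lactone, benzoate and alkenyl iodide should stay intact and the ketone does not react further.

Step 13
Reactants: 22 methyl ketone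
Product: 23 (1Z,3S,5E)-6-iodo-2-methyl-1-{(2R,3S)-5-oxo-3-[1-(triethylsilyloxy)ethenyl]oxolan-2-yl}hepta-1,5-dien-3-yl benzoate
Conditions: TESOTf, Et3N, CH2Cl2, −78 → 0 °C
Reagents that add atoms: triethylsilyl trifluoromethanesulfonate, CC[Si](CC)(CC)OS(=O)(=O)C(F)(F)F
Why: Soft enolisation with silyl triflate and amine removes a proton from the unhindered methyl group, not from the branched C7, and gives the 2-silyloxy-1-alkene (kinetic silyl enol ether formation) without enolate-type β-elimination of the lactone oxygen.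

Step 14
Reactants: 23 lactone with C8 triethylsilyl enol ether and E alkenyl iodide
Product: 25 (3S,6R,7S,8R)-3-benzoyloxy-8-(triethylsilyloxy)germacra-1(10)E,4Z-dien-12,6-olide, via alkylborane 24 (not isolated)
Conditions: 9-BBN, THF, 0 °C → rt; then slow addition to Pd(dppf)Cl2 (15 mol%), AsPh3, aq. K3PO4, DMF/THF, rt → 40 °C (final 2 mM)
Reagents that add atoms: none
Why: 9-BBN adds syn across the electron-rich 1,1-disubstituted enol ether, boron to the terminal C9 and hydrogen to C8; zerovalent palladium then inserts into the C10–I bond with retention, phosphate turns the alkylborane into a borate that hands the primary C9 carbon to palladium, and reductive elimination forms C9–C10. The closest known reaction type is the B-alkyl Suzuki–Miyaura coupling of alkylboranes made from enol ethers, including its macrocyclising variant. The ten-membered carbocycle (ring A) closes by sp3–sp2 reductive elimination from a palladacycle that holds C9 and C10, and the fixed E geometry at C1=C10, the Z alkene C4=C5 and the trans-lactone turn bring the two ends together. The new stereocentre C8 is set by C7: in the rotamer with C7–H eclipsing C8=C9 the C6 side chain shields one face, so boron and hydrogen should arrive from the face flanked by the C11 methylene, giving 8R. The step needs the enol ether to react with 9-BBN before the trisubstituted alkenes and the carbonyl groups (secured by its terminal, electron-rich nature and the bulk of 9-BBN) and ring closure to outrun oligomerisation, β-hydride and β-silyloxy elimination (secured by slow addition at high dilution and the wide bite angle of dppf); oxidative addition to C–I is also much faster than ionisation of the hindered allylic benzoate.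

Step 15
Reactants: 25 ten-membered lactone
Product: 29 (3S,6R,7S,8R)-3-benzoyloxy-8-(triethylsilyloxy)germacra-1(10)E,4Z,11(13)-trien-12,6-olide, via lithium enolate 26 (not isolated), via Mannich base 27 (not isolated), via ammonium iodide 28 (not isolated)
Conditions: LiN(SiMe3)2, THF, −78 °C; CH2=NMe2+ I−, −78 → 0 °C; then MeI, MeOH/CH2Cl2, rt; then aq. NaHCO3, EtOAc, rt
Reagents that add atoms: N,N-dimethylmethyleneiminium iodide, C=[N+](C)C.[I-]
Why: The lactone enolate is aminomethylated at C11, and quaternisation followed by base-induced loss of trimethylamine installs C11=C13 (Eschenmoser methylenation); C11 ends sp2, so no stereocentre is at stake.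

Step 16
Reactants: 29 α-methylene lactone silyl ether
Product: 30 (3S,6R,7R,8R)-3-benzoyloxy-8-hydroxygermacra-1(10)E,4Z,11(13)-trien-12,6-olide
Conditions: HF·pyridine, pyridine, THF, 0 °C → rt
Reagents that add atoms: none
Why: Pyridine-buffered fluoride cleaves the secondary triethylsilyl ether and should leave the benzoate, the Michael acceptor and the acid-sensitive 1(10),4-diene alone.

Step 17
Reactants: 31 (2E)-2-methylbut-2-en-1-ol
Product: 32 [(2S,3S)-2,3-dimethyloxiran-2-yl]methanol
Conditions: Ti(OiPr)4 (10 mol%), L-(+)-diisopropyl tartrate (12 mol%), t-BuOOH, 4 Å MS, CH2Cl2, −20 °C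
Reagents that add atoms: tert-butyl hydroperoxide, CC(C)(C)OO
Why: Sharpless asymmetric epoxidation: with the L-(+)-tartrate the titanium-bound peroxide reaches the face that gives the (2S,3S) epoxy alcohol, as established for E allylic alcohols, and the cis relation of the two methyl groups is inherited from the E alkene.

Step 18
Reactants: 32 [(2S,3S)-2,3-dimethyloxiran-2-yl]methanol
Product: 33 (2R,3S)-2,3-dimethyloxirane-2-carboxylic acid
Conditions: RuCl3 (cat.), NaIO4, CCl4/MeCN/H2O, 0 °C → rt
Reagents that add atoms: water, O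
Why: RuO4 formed catalytically from RuCl3 and NaIO4 oxidises the primary alcohol through the aldehyde hydrate to the acid without opening the epoxide (ruthenium-catalysed periodate oxidation); the label at C2 changes from S to R only because the substituent ranking changes.

Step 19
Reactants: 33 (2R,3S)-2,3-dimethyloxirane-2-carboxylic acid; 30 C8 alcohol
Product: 35 (3S,6R,7R,8R)-3-benzoyloxy-8-{[(2R,3S)-2,3-dimethyloxiran-2-yl]carbonyloxy}germacra-1(10)E,4Z,11(13)-trien-12,6-olide, via mixed anhydride 34 (not isolated)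
Conditions: 2,4,6-Cl3C6H2COCl, Et3N, toluene, rt; then 30, DMAP, toluene, rt
Reagents that add atoms: none
Why: Yamaguchi esterification: DMAP attacks the less hindered epoxy-acyl carbonyl of the mixed anhydride and the acylpyridinium acylates the hindered C8 alcohol with retention at C8 and at both epoxide carbons.

Step 20
Reactants: 35 C8 epoxy ester
Product: 36 target, (1R,3S,6R,7R,8R,10R)-3-benzoyloxy-1,10-epoxy-8-{[(2R,3S)-2,3-dimethyloxiran-2-yl]carbonyloxy}germacra-4Z,11(13)-dien-12,6-olide
Conditions: mCPBA, NaHCO3, CH2Cl2, 0 °C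
Reagents that add atoms: 3-chloroperbenzoic acid, O=C(OO)c1cccc(Cl)c1
Why: Prilezhaev epoxidation: the peracid should attack only the electron-rich C1=C10 (C4=C5 lies between two acyloxy-bearing carbons, C11=C13 is conjugated), stereospecifically and from the outer face of the ring in its preferred conformer, which by analogy with other 1(10)E-germacranolides should give the trans (1R,10R) epoxide.

**Compound list**

1 | but-2-yn-1-ol | CC#CCO | starting material
2 | sodium alkenylalanate: five-membered C3–Al–O ring of the butenol, two 2-methoxyethoxy groups on aluminium (formed in the flask) | [Na+].CC1=CCO[Al-]1(OCCOC)OCCOC | intermediate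
3 | (2Z)-3-iodobut-2-en-1-ol | C/C(I)=C/CO | intermediate
4 | tert-butyl{[(2Z)-3-iodobut-2-en-1-yl]oxy}dimethylsilane | C/C(I)=C/CO[Si](C)(C)C(C)(C)C | intermediate
5 | pent-3-yn-1-ol | CC#CCCO | starting material
6 | alkenylzirconocene chloride: Cp2ZrCl on C4 trans to C2, second Cp2ZrCl on the alkoxide oxygen (formed in the flask) | C/C(=C\CCO[Zr](Cl)(C1C=CC=C1)C1C=CC=C1)[Zr](Cl)(C1C=CC=C1)C1C=CC=C1 | intermediate
7 | (3E)-4-iodopent-3-en-1-ol | OCC/C=C(\C)I | intermediate
8 | (3E)-4-iodopent-3-enal | O=CC/C=C(\C)I | intermediate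
9 | alkenyllithium from 4, lithium in place of iodine and cis to CH2OTBS (formed in the flask) | C/C([Li])=C/CO[Si](C)(C)C(C)(C)C | intermediate
10 | bis-alkenylzinc carrying two alkenyl groups of 9 (formed in the flask) | C/C(=C/CO[Si](C)(C)C(C)(C)C)[Zn]/C(C)=C\CO[Si](C)(C)C(C)(C)C | intermediate
11 | (2Z,4S,6E)-1-[(tert-butyldimethylsilyl)oxy]-7-iodo-3-methylocta-2,6-dien-4-ol | CC(C)(C)[Si](C)(C)OC/C=C(/C)[C@@H](O)C/C=C(\C)I | intermediate
12 | (2Z,4S,6E)-1-[(tert-butyldimethylsilyl)oxy]-7-iodo-3-methylocta-2,6-dien-4-yl benzoate | CC(C)(C)[Si](C)(C)OC/C=C(/C)[C@@H](OC(=O)c1ccccc1)C/C=C(\C)I | intermediate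
13 | (2Z,4S,6E)-1-hydroxy-7-iodo-3-methylocta-2,6-dien-4-yl benzoate | OC/C=C(/C)[C@@H](OC(=O)c1ccccc1)C/C=C(\C)I | intermediate
14 | (2Z,4S,6E)-7-iodo-3-methyl-1-oxoocta-2,6-dien-4-yl benzoate | O=C/C=C(/C)[C@@H](OC(=O)c1ccccc1)C/C=C(\C)I | intermediate
15 | (4S)-4-benzyl-1,3-oxazolidin-2-one | O=C1N[C@@H](Cc2ccccc2)CO1 | starting material
16 | methyl 4-chloro-4-oxobutanoate | COC(=O)CCC(Cl)=O | starting material
17 | methyl 4-[(4S)-4-benzyl-2-oxo-1,3-oxazolidin-3-yl]-4-oxobutanoate | COC(=O)CCC(=O)N1[C@@H](Cc2ccccc2)COC1=O | intermediate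
18 | dibutylboron Z enolate of 17 (formed in the flask) | COC(=O)C/C=C(\OB(CCCC)CCCC)N1[C@@H](Cc2ccccc2)COC1=O | intermediate
19 | syn aldol adduct, methyl ester with free C6 hydroxyl, 6R,7S in germacrane numbering (formed in the flask) | COC(=O)C[C@H](C(=O)N1[C@@H](Cc2ccccc2)COC1=O)[C@H](O)/C=C(/C)[C@@H](OC(=O)c1ccccc1)C/C=C(\C)I | intermediate
20 | (4S)-4-benzyl-3-({(2R,3S)-2-[(1Z,3S,5E)-3-(benzoyloxy)-6-iodo-2-methylhepta-1,5-dien-1-yl]-5-oxooxolan-3-yl}carbonyl)-1,3-oxazolidin-2-one | O=C(N1[C@@H](Cc2ccccc2)COC1=O)[C@H]1CC(=O)O[C@@H]1/C=C(/C)[C@@H](OC(=O)c1ccccc1)C/C=C(\C)I | intermediate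
21 | S-ethyl (2R,3S)-2-[(1Z,3S,5E)-3-(benzoyloxy)-6-iodo-2-methylhepta-1,5-dien-1-yl]-5-oxooxolane-3-carbothioate | CCSC(=O)[C@H]1CC(=O)O[C@@H]1/C=C(/C)[C@@H](OC(=O)c1ccccc1)C/C=C(\C)I | intermediate
22 | (1Z,3S,5E)-1-[(2R,3S)-3-acetyl-5-oxooxolan-2-yl]-6-iodo-2-methylhepta-1,5-dien-3-yl benzoate | CC(=O)[C@H]1CC(=O)O[C@@H]1/C=C(/C)[C@@H](OC(=O)c1ccccc1)C/C=C(\C)I | intermediate
23 | (1Z,3S,5E)-6-iodo-2-methyl-1-{(2R,3S)-5-oxo-3-[1-(triethylsilyloxy)ethenyl]oxolan-2-yl}hepta-1,5-dien-3-yl benzoate | C=C(O[Si](CC)(CC)CC)[C@H]1CC(=O)O[C@@H]1/C=C(/C)[C@@H](OC(=O)c1ccccc1)C/C=C(\C)I | intermediate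
24 | B-alkyl-9-BBN adduct of 23, boron on C9, 8R (formed in the flask) | C1CCC2CCCC1B2C[C@@H](O[Si](CC)(CC)CC)[C@H]1CC(=O)O[C@@H]1/C=C(/C)[C@@H](OC(=O)c1ccccc1)C/C=C(\C)I | intermediate
25 | (3S,6R,7S,8R)-3-benzoyloxy-8-(triethylsilyloxy)germacra-1(10)E,4Z-dien-12,6-olide | O=C1C[C@H]2[C@H](O1)/C=C(/C)[C@@H](OC(=O)c1ccccc1)C/C=C(\C)C[C@H]2O[Si](CC)(CC)CC | intermediate
26 | lithium enolate of 25, C11=C12–OLi (formed in the flask) | [Li]OC1=C[C@H]2[C@H](O1)/C=C(/C)[C@@H](OC(=O)c1ccccc1)C/C=C(\C)C[C@H]2O[Si](CC)(CC)CC | intermediate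
27 | Mannich base: 25 with CH2NMe2 on C11, C11 epimers (formed in the flask) | CN(C)CC1C(=O)O[C@@H]2/C=C(/C)[C@@H](OC(=O)c3ccccc3)C/C=C(\C)C[C@@H](O[Si](CC)(CC)CC)[C@@H]12 | intermediate
28 | trimethylammonium iodide of 27 (formed in the flask) | C[N+](C)(C)CC1C(=O)O[C@@H]2/C=C(/C)[C@@H](OC(=O)c3ccccc3)C/C=C(\C)C[C@@H](O[Si](CC)(CC)CC)[C@@H]12.[I-] | intermediate
29 | (3S,6R,7S,8R)-3-benzoyloxy-8-(triethylsilyloxy)germacra-1(10)E,4Z,11(13)-trien-12,6-olide | C=C1C(=O)O[C@@H]2/C=C(/C)[C@@H](OC(=O)c3ccccc3)C/C=C(\C)C[C@@H](O[Si](CC)(CC)CC)[C@@H]12 | intermediate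
30 | (3S,6R,7R,8R)-3-benzoyloxy-8-hydroxygermacra-1(10)E,4Z,11(13)-trien-12,6-olide | C=C1C(=O)O[C@@H]2/C=C(/C)[C@@H](OC(=O)c3ccccc3)C/C=C(\C)C[C@@H](O)[C@@H]12 | intermediate
31 | (2E)-2-methylbut-2-en-1-ol | C/C=C(\C)CO | starting material
32 | [(2S,3S)-2,3-dimethyloxiran-2-yl]methanol | OC[C@]1(C)O[C@H]1C | intermediate
33 | (2R,3S)-2,3-dimethyloxirane-2-carboxylic acid | OC(=O)[C@]1(C)O[C@H]1C | intermediate
34 | mixed anhydride of 33 with 2,4,6-trichlorobenzoic acid (formed in the flask) | O=C(OC(=O)[C@]1(C)O[C@H]1C)c1c(Cl)cc(Cl)cc1Cl | intermediate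
35 | (3S,6R,7R,8R)-3-benzoyloxy-8-{[(2R,3S)-2,3-dimethyloxiran-2-yl]carbonyloxy}germacra-1(10)E,4Z,11(13)-trien-12,6-olide | C=C1C(=O)O[C@@H]2/C=C(/C)[C@@H](OC(=O)c3ccccc3)C/C=C(\C)C[C@@H](OC(=O)[C@]3(C)O[C@H]3C)[C@@H]12 | intermediate
36 | CNP0324463.5, (1R,3S,6R,7R,8R,10R)-3-benzoyloxy-1,10-epoxy-8-{[(2R,3S)-2,3-dimethyloxiran-2-yl]carbonyloxy}germacra-4Z,11(13)-dien-12,6-olide | C=C1C(=O)O[C@@H]2/C=C(/C)[C@@H](OC(=O)c3ccccc3)C[C@H]3O[C@]3(C)C[C@@H](OC(=O)[C@]3(C)O[C@H]3C)[C@@H]12 | target

**Step count and risks**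

Total steps: 20. Longest linear sequence: 15 steps (1 → 3 → 4 → 11 → 12 → 13 → 14 → 20 → 21 → 22 → 23 → 25 → 29 → 30 → 35 → 36).

The three steps most likely to fail:

1. Step 14. The hydroboration may take place on the face of the enol ether next to C6, because control rests on one rotamer preference about the exocyclic C7–C8 bond; this would invert C8 while leaving the ring closure as planned. The fallback replaces facial control by a stereospecific inversion. It sets out from 23: the same two operations would then give the C8-epimeric alkylborane F1 and from it the C8-epimeric macrocycle F2. Desilylation with HF·pyridine gives the 8S alcohol F3. A Mitsunobu reaction with chloroacetic acid (PPh3, DIAD, toluene) inverts C8 and gives the 8R chloroacetate F4. Thiourea and NaHCO3 in ethanol remove the chloroacetyl group without touching the benzoate and free the 8R alcohol F5. TESOTf and 2,6-lutidine then return to the route at 25.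

2. Step 20. The peracid may approach the other face of C1=C10 if the ten-membered ring populates the conformer that exposes that face, which would give the (1S,10S) epoxide. The fallback replaces substrate control by catalyst control. It sets out from 35 and uses the dioxirane formed from the D-fructose-derived Shi ketone and KHSO5 (K2CO3 buffer, MeCN/dimethoxymethane/H2O, 0 °C). Its spiro transition state sets the (R,R) sense on E trisubstituted alkenes and should again select the electron-rich C1=C10; the route is rejoined directly at 36 with no new intermediate.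

3. Step 5. Uncatalysed addition promoted by lithium and zinc halides, together with enolisation of the β,γ-unsaturated aldehyde, may erode the enantiomeric purity at C3. The fallback sets the stereocentre by reduction instead of addition. It sets out from 4 and 8: alkenyllithium 9 is added to 8 at −78 °C without ligand to give the racemic allylic alcohol F6. Dess–Martin oxidation gives the enone F7. Reduction with BH3·SMe2 and (R)-2-methyl-CBS-oxazaborolidine, in which the alkenyl group acts as the large substituent, should give the 4S alcohol and returns to the route at 11.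

**Further compounds**

F1 | step 14 | C8-epimeric (8S) B-alkyl-9-BBN adduct of 23 | C1CCC2CCCC1B2C[C@H](O[Si](CC)(CC)CC)[C@H]1CC(=O)O[C@@H]1/C=C(/C)[C@@H](OC(=O)c1ccccc1)C/C=C(\C)I
F2 | step 14 | (3S,6R,7S,8S)-3-benzoyloxy-8-(triethylsilyloxy)germacra-1(10)E,4Z-dien-12,6-olide | O=C1C[C@H]2[C@H](O1)/C=C(/C)[C@@H](OC(=O)c1ccccc1)C/C=C(\C)C[C@@H]2O[Si](CC)(CC)CC
F3 | step 14 | (3S,6R,7R,8S)-3-benzoyloxy-8-hydroxygermacra-1(10)E,4Z-dien-12,6-olide | O=C1C[C@H]2[C@H](O1)/C=C(/C)[C@@H](OC(=O)c1ccccc1)C/C=C(\C)C[C@@H]2O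
F4 | step 14 | (3S,6R,7R,8R)-3-benzoyloxy-8-(chloroacetoxy)germacra-1(10)E,4Z-dien-12,6-olide | O=C1C[C@H]2[C@H](O1)/C=C(/C)[C@@H](OC(=O)c1ccccc1)C/C=C(\C)C[C@H]2OC(=O)CCl
F5 | step 14 | (3S,6R,7R,8R)-3-benzoyloxy-8-hydroxygermacra-1(10)E,4Z-dien-12,6-olide | O=C1C[C@H]2[C@H](O1)/C=C(/C)[C@@H](OC(=O)c1ccccc1)C/C=C(\C)C[C@H]2O
F0 | step 20 | none | none
F6 | step 5 | racemic (2Z,6E)-1-[(tert-butyldimethylsilyl)oxy]-7-iodo-3-methylocta-2,6-dien-4-ol | CC(C)(C)[Si](C)(C)OC/C=C(/C)C(O)C/C=C(\C)I
F7 | step 5 | (2Z,6E)-1-[(tert-butyldimethylsilyl)oxy]-7-iodo-3-methylocta-2,6-dien-4-one | CC(C)(C)[Si](C)(C)OC/C=C(/C)C(=O)C/C=C(\C)I
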